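**Plan**

1. The retrosynthesis opens ring C at O1–C2 (a ring A phenol displacing an amine from an aminomethylene carbon), then cuts both bonds of the C4 carbonyl, C4a–C4 and C4–C3, and finally the C2=C3 bond of the resulting styryl enamine.
2. The enabling feature is that C4 is an isolated carbonyl carbon whose only neighbours are C4a of the symmetrically trioxygenated ring A and C3, the carbon that bears ring B. It can therefore enter as carbon monoxide between an aryl iodide and the nucleophilic β-carbon of an enamine that already holds C2, C3 and ring B.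
3. Forward, the ring A iodide (two steps from phloroglucinol) and the ring B enamine (bromination, Dakin oxidation, prenylation, formylation and Horner–Wittig aminomethylenation from 2,5-dimethoxybenzaldehyde) are joined with CO to an open-chain enaminone; no ring forms there.
4. Ring C is the only ring built and it closes last, when fluoride frees the ring A phenols and one of them displaces morpholine at C2.
5. The target has no stereocentre and no stereogenic double bond; the E geometry of the enamine and enaminone is transient and vanishes on ring closure.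

Key step: step 9

Remark on the chemistry: ring A is carried as its tris(tert-butyldimethylsilyl) ether, because fluoride unmasking spares the aryl prenyl ether, which the protic acid needed for acetal protecting groups would cleave. Push–pull enaminones isomerise freely about the C2=C3 bond, so the E geometry drawn for the enaminone is of no consequence.

**Route**

Step 1
Reactants: 1 phloroglucinol
Product: 2 2-iodobenzene-1,3,5-triol
Conditions: I2 (1.0 equiv), NaHCO3 (1.1 equiv), THF/H2O 1:1, 0 °C; used promptly
Reagents that add atoms: iodine, II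
Why: Electrophilic aromatic iodination of a very electron-rich arene whose three free positions are equivalent, so one equivalent of iodine should give a single mono-iodide.

Step 2
Reactants: 2 2-iodobenzene-1,3,5-triol
Product: 3 2-iodo-1,3,5-tris(tert-butyldimethylsilyloxy)benzene
Conditions: TBSCl (3.6 equiv), imidazole (7 equiv), DMF, rt
Reagents that add atoms: tert-butyldimethylsilyl chloride, CC(C)(C)[Si](C)(C)Cl
Why: Standard imidazole-mediated silylation of phenols, which also works for hydroxyls flanking an iodine, and gives a base-stable, fluoride-labile protected iodide.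

Step 3
Reactants: 4 2,5-dimethoxybenzaldehyde
Product: 5 4-bromo-2,5-dimethoxybenzaldehyde
Conditions: Br2 (1.1 equiv), AcOH, rt; recrystallisation from EtOH
Reagents that add atoms: bromine, BrBr
Why: Electrophilic aromatic bromination goes ortho to the C5 methoxy group at the less hindered C4, and any minor ortho isomer should be removed by recrystallisation.

Step 4
Reactants: 5 4-bromo-2,5-dimethoxybenzaldehyde
Product: 7 4-bromo-2,5-dimethoxyphenol, via aryl formate 6 (not isolated)
Conditions: mCPBA (1.3 equiv), CH2Cl2, 0 °C → rt; then K2CO3 (0.2 equiv), MeOH, rt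
Reagents that add atoms: 3-chloroperoxybenzoic acid, OOC(=O)c1cccc(Cl)c1
Why: In this Baeyer–Villiger (Dakin-type) oxidation the ortho-methoxy aryl group migrates in preference to hydrogen, and the aryl formate is methanolysed in the same flask to the phenol.

Step 5
Reactants: 7 4-bromo-2,5-dimethoxyphenol; 8 prenyl bromide
Product: 9 1-bromo-2,5-dimethoxy-4-(3-methylbut-2-enyloxy)benzene
Conditions: K2CO3 (2 equiv), acetone, reflux
Reagents that add atoms: none
Why: Williamson ether synthesis; the phenoxide attacks the primary allylic bromide by SN2 at oxygen under carbonate/acetone conditions.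

Step 6
Reactants: 9 1-bromo-2,5-dimethoxy-4-(3-methylbut-2-enyloxy)benzene
Product: 12 2,5-dimethoxy-4-(3-methylbut-2-enyloxy)benzaldehyde, via aryllithium 10 (not isolated), via lithium hemiaminal alkoxide 11 (not isolated)
Conditions: n-BuLi (1.05 equiv), THF, −78 °C; DMF (2 equiv), −78 → 0 °C; H2O
Reagents that add atoms: N,N-dimethylformamide, CN(C)C=O
Why: Bromine–lithium exchange at −78 °C outruns deprotonation of the allylic ether, and formylation of the methoxy-stabilised aryllithium with DMF (Bouveault aldehyde synthesis) avoids acidic Vilsmeier conditions that would endanger the prenyl ether.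

Step 7
Reactants: 13 diphenylphosphine oxide; 14 morpholine
Product: 15 4-[(diphenylphosphoryl)methyl]morpholine
Conditions: paraformaldehyde (1.1 equiv), toluene, 90 °C, 4 Å molecular sieves
Reagents that add atoms: paraformaldehyde (as formaldehyde), C=O
Why: Phospha-Mannich (Kabachnik–Fields) condensation; the iminium ion from morpholine and formaldehyde is trapped by the P–H compound to give the α-aminomethyl phosphine oxide.

Step 8
Reactants: 12 2,5-dimethoxy-4-(3-methylbut-2-enyloxy)benzaldehyde; 15 4-[(diphenylphosphoryl)methyl]morpholine
Product: 18 (E)-4-{2-[2,5-dimethoxy-4-(3-methylbut-2-enyloxy)phenyl]vinyl}morpholine, via lithiated phosphine oxide 16 (not isolated), via lithium alkoxide adduct 17 (not isolated)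
Conditions: 15 (1.1 equiv), n-BuLi (1.1 equiv), THF, −78 °C; 12, −78 °C → rt; KOtBu (1.2 equiv), rt; non-aqueous work-up (pentane, filtration under argon)
Reagents that add atoms: none
Why: Horner–Wittig enamine synthesis; the α-amino phosphine oxide anion adds to the non-enolisable aldehyde, and the potassium alkoxide loses diphenylphosphinate by syn elimination to give the conjugated styryl enamine, expected as the E isomer and made without acid or a free arylacetaldehyde.

Step 9
Reactants: 3 2-iodo-1,3,5-tris(tert-butyldimethylsilyloxy)benzene; 19 carbon monoxide; 18 (E)-4-{2-[2,5-dimethoxy-4-(3-methylbut-2-enyloxy)phenyl]vinyl}morpholine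
Product: 20 (E)-2-[2,5-dimethoxy-4-(3-methylbut-2-enyloxy)phenyl]-3-(morpholin-4-yl)-1-[2,4,6-tris(tert-butyldimethylsilyloxy)phenyl]prop-2-en-1-one
Conditions: Pd(OAc)2 (5 mol%), 4,5-bis(diphenylphosphino)-9,9-dimethylxanthene (7.5 mol%), Et3N (3 equiv), CO (5 bar), 18 (1.5 equiv), dry toluene, 4 Å molecular sieves, 80 °C
Reagents that add atoms: none
Why: Proposed new method: zerovalent palladium, formed in the flask from Pd(OAc)2 and the diphosphine, inserts into the C–I bond of 3, CO insertion relieves the di-ortho strain and gives a divalent aroylpalladium iodide (in equilibrium with the free aroyl iodide by reductive elimination), and the nucleophilic β-carbon of enamine 18 attacks the acyl carbon to give an α-aroyl iminium ion that Et3N deprotonates to the push–pull enaminone 20 while zerovalent palladium is returned. The closest known reactions are the palladium-catalysed carbonylative α-arylation of ketone enolates to 1,3-diketones, the carbonylative acylation of pyrroles and indoles by aryl iodides and CO, and the Stork acylation of enamines by aroyl chlorides. No ring closes and no stereocentre forms; the two new bonds are C4a–C4 and C4–C3. The step needs acylation to beat CO-free arylation and attack at nitrogen: the two ortho silyloxy groups slow direct arylation while CO insertion stays fast, the wide-bite-angle diphosphine and CO pressure favour the acyl path, N-acylation of a tertiary enamine is reversible, and the β-carbon is the only nucleophilic carbon, so ring B ends up on C3 by construction. Oxidative addition into the C–I bond should far outpace ionisation of the trisubstituted allylic aryl ether, so the prenyl group should survive, and the symmetry of ring A means only one iodide and one acyl regiochemistry exist.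

Step 10
Reactants: 20 (E)-2-[2,5-dimethoxy-4-(3-methylbut-2-enyloxy)phenyl]-3-(morpholin-4-yl)-1-[2,4,6-tris(tert-butyldimethylsilyloxy)phenyl]prop-2-en-1-one
Product: 22 brandisianin A, via triphenol enaminone 21 (not isolated)
Conditions: Bu4NF (3.5 equiv), AcOH (5 equiv), THF, 0 °C → rt; then 40 °C, argon
Reagents that add atoms: none
Why: Buffered fluoride cleaves the three aryl silyl ethers without touching the prenyl or methyl ethers, and an ortho phenol of ring A then adds to C2 of the protonated enaminone (6-endo-trig oxa-Michael addition) and morpholine is eliminated, the usual enaminone-to-chromone closure; either ortho oxygen gives the same pyranone.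

**Compound list**

1 | phloroglucinol (benzene-1,3,5-triol) | Oc1cc(O)cc(O)c1 | starting material
2 | 2-iodobenzene-1,3,5-triol | Oc1cc(O)c(I)c(O)c1 | intermediate
3 | 2-iodo-1,3,5-tris(tert-butyldimethylsilyloxy)benzene | CC(C)(C)[Si](C)(C)Oc1cc(O[Si](C)(C)C(C)(C)C)c(I)c(O[Si](C)(C)C(C)(C)C)c1 | intermediate
4 | 2,5-dimethoxybenzaldehyde | COc1ccc(OC)c(C=O)c1 | starting material
5 | 4-bromo-2,5-dimethoxybenzaldehyde | O=Cc1cc(OC)c(Br)cc1OC | intermediate
6 | 4-bromo-2,5-dimethoxyphenyl formate | O=COc1cc(OC)c(Br)cc1OC | intermediate
7 | 4-bromo-2,5-dimethoxyphenol | Oc1cc(OC)c(Br)cc1OC | intermediate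
8 | prenyl bromide (1-bromo-3-methylbut-2-ene) | CC(C)=CCBr | starting material
9 | 1-bromo-2,5-dimethoxy-4-(3-methylbut-2-enyloxy)benzene | CC(C)=CCOc1cc(OC)c(Br)cc1OC | intermediate
10 | [2,5-dimethoxy-4-(3-methylbut-2-enyloxy)phenyl]lithium | [Li]c1cc(OC)c(OCC=C(C)C)cc1OC | intermediate
11 | lithium (dimethylamino)[2,5-dimethoxy-4-(3-methylbut-2-enyloxy)phenyl]methanolate | [Li]OC(N(C)C)c1cc(OC)c(OCC=C(C)C)cc1OC | intermediate
12 | 2,5-dimethoxy-4-(3-methylbut-2-enyloxy)benzaldehyde | O=Cc1cc(OC)c(OCC=C(C)C)cc1OC | intermediate
13 | diphenylphosphine oxide | O=[PH](c1ccccc1)c1ccccc1 | starting material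
14 | morpholine | C1COCCN1 | starting material
15 | 4-[(diphenylphosphoryl)methyl]morpholine | O=P(CN1CCOCC1)(c1ccccc1)c1ccccc1 | intermediate
16 | [(diphenylphosphoryl)(morpholin-4-yl)methyl]lithium | [Li]C(N1CCOCC1)P(=O)(c1ccccc1)c1ccccc1 | intermediate
17 | lithium 1-[2,5-dimethoxy-4-(3-methylbut-2-enyloxy)phenyl]-2-(diphenylphosphoryl)-2-(morpholin-4-yl)ethanolate (diastereomer mixture) | [Li]OC(c1cc(OC)c(OCC=C(C)C)cc1OC)C(N1CCOCC1)P(=O)(c1ccccc1)c1ccccc1 | intermediate
18 | (E)-4-{2-[2,5-dimethoxy-4-(3-methylbut-2-enyloxy)phenyl]vinyl}morpholine | O1CCN(CC1)/C=C/c1cc(OC)c(OCC=C(C)C)cc1OC | intermediate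
19 | carbon monoxide | [C-]#[O+] | starting material
20 | (E)-2-[2,5-dimethoxy-4-(3-methylbut-2-enyloxy)phenyl]-3-(morpholin-4-yl)-1-[2,4,6-tris(tert-butyldimethylsilyloxy)phenyl]prop-2-en-1-one | O1CCN(CC1)/C=C(\c1cc(OC)c(OCC=C(C)C)cc1OC)C(=O)c1c(O[Si](C)(C)C(C)(C)C)cc(O[Si](C)(C)C(C)(C)C)cc1O[Si](C)(C)C(C)(C)C | intermediate
21 | (E)-2-[2,5-dimethoxy-4-(3-methylbut-2-enyloxy)phenyl]-3-(morpholin-4-yl)-1-(2,4,6-trihydroxyphenyl)prop-2-en-1-one | O1CCN(CC1)/C=C(\c1cc(OC)c(OCC=C(C)C)cc1OC)C(=O)c1c(O)cc(O)cc1O | intermediate
22 | brandisianin A, 3-[2,5-dimethoxy-4-(3-methylbut-2-enyloxy)phenyl]-5,7-dihydroxychromen-4-one | COc1cc(-c2coc3cc(O)cc(O)c3c2=O)c(OC)cc1OCC=C(C)C | target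

**Step count and risks**

Total step count: 10. Longest linear sequence: 7 steps (steps 3, 4, 5, 6, 8, 9, 10 from 2,5-dimethoxybenzaldehyde). The ring A branch (steps 1, 2) and the reagent branch (step 7) are shorter.

Steps most likely to fail:

1. Step 9. The hindered aroylpalladium may be captured too slowly by the enamine, so that CO-free arylation, aminocarbonylation by morpholine released from adventitious hydrolysis, or palladium-induced ionisation of the allylic ether takes over. Fallback: the same two bonds are made stoichiometrically from 3. Iodine–magnesium exchange with i-PrMgCl·LiCl in THF at −20 °C gives [2,4,6-tris(tert-butyldimethylsilyloxy)phenyl]magnesium chloride F1. CO2 then delivers C4 as 2,4,6-tris(tert-butyldimethylsilyloxy)benzoic acid F2. 1-Chloro-N,N,2-trimethylprop-1-en-1-amine in CH2Cl2 converts the acid under neutral conditions into 2,4,6-tris(tert-butyldimethylsilyloxy)benzoyl chloride F3. Stork acylation of enamine 18 with F3 and Et3N in CH2Cl2 at 0 °C returns to the route at 20.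

2. Step 10. After desilylation, hydrolysis of the enaminone with retro-Claisen loss of the C2 carbon, or air oxidation of the electron-rich triphenolate, may compete with ring closure. Fallback: from 20, aqueous KOH in EtOH at reflux under argon removes the silyl groups and the aminomethylene carbon together and converges all material on the deoxybenzoin 2-[2,5-dimethoxy-4-(3-methylbut-2-enyloxy)phenyl]-1-(2,4,6-trihydroxyphenyl)ethanone F4. The one-carbon unit is then put back and ring C closed by the classical deoxybenzoin method, N,N-dimethylformamide dimethyl acetal in THF at 60 °C, which comes back to the route at 22.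

3. Step 8. The phosphine oxide adduct may not eliminate completely, or the enamine may hydrolyse during isolation. Fallback: from 9, bromine–lithium exchange as in step 6 gives aryllithium 10, which opens ethylene oxide (THF, −78 °C → rt) to 2-[2,5-dimethoxy-4-(3-methylbut-2-enyloxy)phenyl]ethanol F5. Dess–Martin periodinane buffered with NaHCO3 in CH2Cl2 gives 2-[2,5-dimethoxy-4-(3-methylbut-2-enyloxy)phenyl]acetaldehyde F6. Condensation with morpholine 14 over 4 Å molecular sieves in toluene returns to the route at 18, used as its toluene solution in step 9.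

**Further compounds**

F1 | step 9 | [2,4,6-tris(tert-butyldimethylsilyloxy)phenyl]magnesium chloride | Cl[Mg]c1c(O[Si](C)(C)C(C)(C)C)cc(O[Si](C)(C)C(C)(C)C)cc1O[Si](C)(C)C(C)(C)C
F2 | step 9 | 2,4,6-tris(tert-butyldimethylsilyloxy)benzoic acid | OC(=O)c1c(O[Si](C)(C)C(C)(C)C)cc(O[Si](C)(C)C(C)(C)C)cc1O[Si](C)(C)C(C)(C)C
F3 | step 9 | 2,4,6-tris(tert-butyldimethylsilyloxy)benzoyl chloride | ClC(=O)c1c(O[Si](C)(C)C(C)(C)C)cc(O[Si](C)(C)C(C)(C)C)cc1O[Si](C)(C)C(C)(C)C
F4 | step 10 | 2-[2,5-dimethoxy-4-(3-methylbut-2-enyloxy)phenyl]-1-(2,4,6-trihydroxyphenyl)ethanone | O=C(Cc1cc(OC)c(OCC=C(C)C)cc1OC)c1c(O)cc(O)cc1O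
F5 | step 8 | 2-[2,5-dimethoxy-4-(3-methylbut-2-enyloxy)phenyl]ethanol | OCCc1cc(OC)c(OCC=C(C)C)cc1OC
F6 | step 8 | 2-[2,5-dimethoxy-4-(3-methylbut-2-enyloxy)phenyl]acetaldehyde | O=CCc1cc(OC)c(OCC=C(C)C)cc1OC
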